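(Its constants were chosen freely; the result is computed.)

Count the partner first.

starting material 0.80 M (fed, over 10 s); partner 0.600 equiv; time 2.0 h; the fed solution adds 0.25 times the starting volume

    starting material + partner → target (k1 = 0.34 /M/s)
    starting material + 2 partner → side product (k2 = 2.4 /M²/s)

* the state of affairs at 2.0 h: stopped, and by what, or still going (all of the starting material has reacted / forward and back rates have come level / the partner has run out first / it is still moving)
* share of the starting material used up at 2.0 h
* target at 2.0 h, in percent of the starting material charged
* side product at 2.0 h, in percent of the starting material charged

- a step written with two of one species runs at k times the square of its concentration and takes two of it each time
- every charge counts on the volume at the start, and the solution that is fed holds the whole dose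
- the reaction counts as stopped when no species that holds the starting material changes by six tenths of a point or more over the second half of the time
- run time (flask): 2.0 h

This flask gets 0.480 M of partner against 0.80 M of starting material, and each step takes at least one partner per starting material, so the partner is the limiting reagent.

Does it finish in time? Even if each partner took one starting material, at least 0.256 M of starting material stands after the feed. The partner's half-life is then at most 7.96 s, far shorter than 2.0 h, so I expect this flask to stop with its partner used up.

What then is the split? Both steps are first order in starting material, so it cancels from their ratio. Side product forms over target as [partner] over the tie concentration 0.142 M, the first rate constant over the second, which is the [partner] at which both steps run level. This charge starts at 3.38 times the tie.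

I freeze the volume. Each target then costs 1 + 2[partner]/tie of partner, and running the charge down to zero gives target = (tie/2)·ln(1 + 2·charge/tie). The starting volume gives 18.2% and the full volume 20.6%, and the volume of this flask runs between the two, so I expect its target between them. The partner balance puts side product at 19.7% to 20.9% and conversion at 39.1% to 40.3%.

The forecast says the partner has run out first, with conversion 39.7%, target 19.5% and side product 20.3%, noting that “Early on, starting material is scarce and the partner concentration is high”.

In this flask the partner has run out first, with 0% of its charge left at 2.00 h: conversion 39.7%, target 19.4%, side product 20.3%. At 9.13 × 10⁻⁴ h its side-product step uses partner 3.7 times as fast as its target step, which reads as [partner] near 0.263 M, above the tie concentration. In the neighbour charged with 0.48 M of starting material, partner begins at 0.288 M, and the same tie concentration brackets target at 24.0% to 26.7%; that neighbour gives 25.7%.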